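The runs were computed with constants of no real substance; scatter was added.

Left-handed product is the reading to follow in this flask, which is the alpha run carried on. Its course has a crossing, where gain stops paying for loss.

| setting | alpha | zeta | flask |
|---|---|---|---|
| left-handed substrate | 0.050 M | 0.025 M | 0.050 M |
| right-handed substrate | 0.050 M | 0.025 M | 0.050 M |
| reagent | 0.11 M | 0.11 M | 0.110 M |
| remark | the very flask that is asked about, followed so far | run made earlier |  |
| time |  |  | 6.0 min |

- alpha (time / min: left-handed product / %): 0.200: 37.5; 0.333: 42.8; 0.417: 43.6; 0.667: 45.0; 1.00: 46.3; 1.50: 46.3; 2.50: 44.9
- zeta (time / min: left-handed product / %): 0.333: 48.7; 1.00: 57.4; 1.50: 58.0; 2.50: 58.1; 4.00: 55.6; 5.00: 53.8; 6.00: 54.1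

(standard deviation of a reading: 0.5 percentage points)

- reagent is single-handed; left-handed substrate and right-handed substrate are mirror images of each other, charged as a racemate, each of them at the stated concentration
- what may be going on: 2 reagent -> homo dimer; left-handed substrate <-> right-handed substrate; left-handed product <-> right-handed product; reagent + left-handed substrate -> left-handed product; reagent + right-handed substrate -> right-handed product
- the handed part of reagent does not stay in what it makes, so the products of the two hands are mirror images too

* amount of left-handed product in percent of the left-handed substrate and right-handed substrate together charged, at 20 s, 1.5 min and 6.0 min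

Find the crossing first. The alpha run reads 46.3% at 1.00 min and 46.3% at 1.50 min, so put it there. Keep those readings for the two early points: 42.8% at 0.333 min is already the reading at 20 s.

Now turn the last point round and ask what would hold left-handed product level until 6.0 min. Gain would have to match the fall rate, the fraction of the charge lost as left-handed product per minute past the top. Read it from the zeta run, which is followed further past its top than the alpha run:

fall rate = (58.1% − 54.1%) / (6.00 min − 2.50 min) = 0.0114 min⁻¹

Level until 6.0 min needs 5.13% of the charge as new left-handed product. Expect no such gain: the zeta run, with twice the reagent per substrate, still falls, and the alpha run has begun to, reading 44.9% at 2.50 min. My own line: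

46.3% − 0.0114 min⁻¹ × 4.50 min = 41.2%

The forecast says 42.8%, 46.2% and 41.8%, noting “Both runs then lose about 1.2 points per minute”. Its last point stands above mine.

The flask gives 42.1%, 46.2% and 40.1%.

    2 reagent → homo dimer (k = 0.620 M⁻¹ s⁻¹)
    left-handed substrate ⇌ right-handed substrate (k = 0.230 s⁻¹)
    left-handed product ⇌ right-handed product (k = 0.00140 s⁻¹)
    reagent + left-handed substrate → left-handed product (k = 2.10 M⁻¹ s⁻¹)
    reagent + right-handed substrate → right-handed product (k = 0.760 M⁻¹ s⁻¹)

By 3.00 min reagent stands at 0%, and from there to 6.00 min right-handed product climbs from 25.3% to 28.9% while left-handed product drops from 43.8% to 40.1%. Run the fall rate down from 46.2% over 4.50 min: it lands at 41.1%, and the flask stands at 40.1%.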